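The data stem from a simulated flask on assumed constants.

In the closed, stirred vessel, starting material S and partner R make target, and the quick number wanted is the share of S turned in the ash flask, whose charges are twice those of the elm flask.

| setting | elm | birch | maple | ash |
|---|---|---|---|---|
| starting material | 0.800 M | 0.800 M | 0.800 M | 1.60 M |
| partner | 0.960 M | 1.40 M | 0.960 M | 1.90 M |
| target |  |  | 0.240 M |  |
| time |  |  |  | 54 min |

| run | time / min | [target] / M |
|---|---|---|
| elm run | 4.1 | 0.114 |
| elm run | 12 | 0.296 |
| elm run | 24 | 0.458 |
| elm run | 38 | 0.591 |
| elm run | 54 | 0.664 |
| birch run | 4.1 | 0.161 |
| birch run | 12 | 0.401 |
| birch run | 24 | 0.577 |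
| birch run | 38 | 0.682 |
| birch run | 54 | 0.755 |
| maple run | 4.1 | 0.377 |
| maple run | 12 | 0.564 |
| maple run | 24 | 0.746 |
| maple run | 38 | 0.856 |
| maple run | 54 | 0.925 |

(readings scatter by 0.006 M)

* the power of [partner] that the first rate follows, about the charge of the elm run; measure it at two percent of starting material made into target
* target in the ash run at 54 min, as a share of the starting material charged

- Overall: starting material + partner -> target.
- Constant volume, constant temperature.
- Bound and free are read together.
- "The second partner" is partner.
- An order is taken over about fifteen percent of the charge, up and down.

The fraction left says more here than the fraction made. The elm flask at 54 min keeps 17.0% of its S, which is 1.77 lives run, a life count L being the natural logarithm of the S charged over the S left, the time-integral of a pseudo-first-order constant. L is no pure function of the partner charge, since partner is consumed along with S, and the maple flask, seeded with target, has run 1.94 lives by 54 min, further than the elm flask's 1.77. The ash flask does keep partner to S at 1.19 against 1.20 in the elm flask, so a rough reckoning, which sets aside the larger amount of target made in the ash flask, can scale the elm count by a power of partner. The first readings, at 4.1 min, stand at 1.41 for birch over elm against a partner ratio of 1.46, which reads as an order of 0.915, with a scatter of 5.26% on the elm reading. Scaling the elm count by the ash partner ratio to that power gives 3.31 lives, so this reply's own reckoning leaves 3.65% of the S and turns 96.3%. The forecast sent along differs a little: it gives an order of 1 and 96%, reached by integrating a rate that climbs with target, and it chose to “shade that down slightly in case of saturation or reversibility”.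

The flask gives an order of 0.86 and 95.3%.

    starting material + partner → target (0.1086 M⁻¹ min⁻¹)
    starting material + 2 partner → target + partner (0.7320 M⁻² min⁻¹)
    starting material + partner + target → 2 target (0.1530 M⁻² min⁻¹)
    2 partner ⇌ idle reagent dimer, settled at all times (12.70 M⁻¹)

The ash flask's 95.3% amounts to 3.05 lives, fewer than the 3.31 reckoned, and 1.72 times the elm count for a partner ratio of 1.98. The joining of two partner to idle reagent dimer holds the order in partner about the elm charge at 0.86, against 1.9 without that joining.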